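The target is disconnected at all eight C–Br bonds, back to a halogen-free triaryl diether. Every C–H to be substituted sits ortho to an oxygen donor: B3 and B6 on the tetra-oxygenated central ring B, C3' and C5' beside the C4' hydroxyl of each outer ring (rings A and C), and C2' beside the ether oxygen at C1'. One bromination with eight equivalents of Br2 should therefore install all eight halogens. The precursor is 1,4-bis(4-hydroxyphenoxy)-2,5-dimethoxybenzene: free outer phenols to steer the halogens, ring B masked as its dimethyl ether against quinone formation. A double Ullmann coupling and a hydrogenolysis build it; BBr3 demethylation finishes.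

Key step: step 3

Atom labels: ring B is the central ring (B1 and B4 carry the aryloxy groups, B2 and B5 the oxygens that end as OH, B3 and B6 the bromines); each outer ring is numbered from its ether carbon C1' to its hydroxyl carbon C4'.
Assumption: the target has no stereocentre and its diaryl ether bonds are taken as freely rotating, so no stereocontrol is needed; the diiodide is chosen over the dibromide as ring B building block because its C–I bonds couple more readily.

Step 1
Reactants: 1 1,4-diiodo-2,5-dimethoxybenzene; 2 4-(benzyloxy)phenol (2.5 equiv)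
Product: 3 1,4-bis[4-(benzyloxy)phenoxy]-2,5-dimethoxybenzene
Conditions: CuI (20 mol %), N,N-dimethylglycine·HCl (40 mol %), Cs2CO3 (5 equiv), 1,4-dioxane, 100 °C, Ar
Reagents that add atoms: none
Why: Ullmann diaryl ether synthesis, in which the monovalent copper catalyst CuI, ligated by N,N-dimethylglycine, inserts into each C–I bond of the electron-rich diiodide and couples it with the caesium phenoxide of 2, whose benzyl ether leaves only one nucleophilic oxygen per hydroquinone unit so that no oligomer can form.

Step 2
Reactants: 3 1,4-bis[4-(benzyloxy)phenoxy]-2,5-dimethoxybenzene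
Product: 4 4,4'-[(2,5-dimethoxy-1,4-phenylene)bis(oxy)]diphenol
Conditions: H2 (1 atm), 10% Pd/C, THF/MeOH, rt
Reagents that add atoms: none
Why: Catalytic hydrogenolysis of benzyl aryl ethers over Pd/C cleaves only the two benzylic C–O bonds, and because no halogen is present yet the methyl and diaryl ethers should pass unchanged.

Step 3
Reactants: 4 4,4'-[(2,5-dimethoxy-1,4-phenylene)bis(oxy)]diphenol
Product: 6 4,4'-[(2,5-dibromo-3,6-dimethoxy-1,4-phenylene)bis(oxy)]bis(2,3,6-tribromophenol), via hexabromo bis-phenol 5 (not isolated)
Conditions: Br2 (6.0 equiv), dry 1,2-dichloroethane, 0 °C → rt; then Br2 (2.05 equiv), FeBr3 (5 mol %), 45 °C, dark; aq. NaHSO3 quench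
Reagents that add atoms: bromine, BrBr
Why: The step is a sequence of eight electrophilic aromatic substitutions through arenium ions, each releasing HBr, with the Lewis acid FeBr3 polarising Br2 for the last and slowest pair. The closest known reaction type is the exhaustive ring bromination of phenols and hydroxylated diphenyl ethers; no ring is closed and no stereocentre is formed. The free C4' hydroxyl is the strongest donor of each outer ring and should direct the first bromines to C3' and C5', while ring B, activated by four oxygens, has only B3 and B6 open, so the hexabromide 5 should form cleanly in the cold stage. After that only the homotopic C2' and C6' remain on each outer ring, and they are activated by the ether oxygen at C1', whose lone pair is pushed toward the outer ring because the now fully substituted ring B twists out of conjugation. The step must stop at one bromine per outer ring, which is secured by the inductive and steric deactivation that the new C2' bromine (meta to C6') imposes and by charging exactly eight equivalents of Br2. The methyl ethers keep ring B from being oxidised to a quinone, and the dry, non-nucleophilic solvent keeps reversible ipso attack at C1' from ending in oxidative cleavage of the diaryl ether.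

Step 4
Reactants: 6 4,4'-[(2,5-dibromo-3,6-dimethoxy-1,4-phenylene)bis(oxy)]bis(2,3,6-tribromophenol)
Product: 7 2,5-dibromo-3,6-bis(2,3,5-tribromo-4-hydroxyphenoxy)benzene-1,4-diol (CNP0163357.0)
Conditions: BBr3 (6 equiv), CH2Cl2, −78 °C → rt, Ar; then ice/H2O, aq. Na2S2O4 wash
Reagents that add atoms: none
Why: Lewis acid-mediated O-demethylation, in which BBr3 complexes the two twisted, basic methyl ether oxygens of ring B and bromide removes the methyl groups by SN2 as MeBr, while diaryl ether C–O and aryl C–Br bonds are inert to BBr3 and the dithionite wash keeps the freed ring B hydroquinone reduced.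

Compound list
1 | 1,4-diiodo-2,5-dimethoxybenzene | COc1cc(I)c(OC)cc1I | starting material
2 | 4-(benzyloxy)phenol | Oc1ccc(OCc2ccccc2)cc1 | starting material
3 | 1,4-bis[4-(benzyloxy)phenoxy]-2,5-dimethoxybenzene | COc1cc(Oc2ccc(OCc3ccccc3)cc2)c(OC)cc1Oc1ccc(OCc2ccccc2)cc1 | intermediate
4 | 4,4'-[(2,5-dimethoxy-1,4-phenylene)bis(oxy)]diphenol | COc1cc(Oc2ccc(O)cc2)c(OC)cc1Oc1ccc(O)cc1 | intermediate
5 | 4,4'-[(2,5-dibromo-3,6-dimethoxy-1,4-phenylene)bis(oxy)]bis(2,6-dibromophenol) (hexabromo bis-phenol) | COc1c(Br)c(Oc2cc(Br)c(O)c(Br)c2)c(OC)c(Br)c1Oc1cc(Br)c(O)c(Br)c1 | intermediate (not isolated)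
6 | 4,4'-[(2,5-dibromo-3,6-dimethoxy-1,4-phenylene)bis(oxy)]bis(2,3,6-tribromophenol) | COc1c(Br)c(Oc2cc(Br)c(O)c(Br)c2Br)c(OC)c(Br)c1Oc1cc(Br)c(O)c(Br)c1Br | intermediate
7 | 2,5-dibromo-3,6-bis(2,3,5-tribromo-4-hydroxyphenoxy)benzene-1,4-diol | Oc1c(Br)cc(Oc2c(O)c(Br)c(Oc3cc(Br)c(O)c(Br)c3Br)c(O)c2Br)c(Br)c1Br | target

Total step count: 4
Longest linear sequence: 4 steps (1 → 3 → 4 → 6 → 7)

Steps most likely to fail

Step 3 (key step). The count of bromines ortho to the ether oxygens may drift, either by stalling at the hexa- or heptabromide stage or by a second substitution at C6'. Ipso attack at C1' may also turn into oxidative cleavage of the diaryl ether. The fallback sets out from 2 and returns at 6, and brings the C2' bromines in before the ether bonds are made. Phenol 2 would be monobrominated ortho to its free hydroxyl with N-bromosuccinimide (1.0 equiv, MeCN, 0 °C) to give 4-(benzyloxy)-2-bromophenol F1. F1 would be coupled twice with diiodide 1 under the step 1 conditions at 90 °C, where the C–I bonds should react well ahead of the electron-rich C–Br bond, to give 1,4-bis[4-(benzyloxy)-2-bromophenoxy]-2,5-dimethoxybenzene F2. The benzyl ethers would be removed without reducing C–Br by BCl3 and pentamethylbenzene (CH2Cl2, −78 °C) to give 4,4'-[(2,5-dimethoxy-1,4-phenylene)bis(oxy)]bis(3-bromophenol) F3. Six equivalents of Br2 (CH2Cl2, 0 °C → rt, no Lewis acid) should then fill only the hydroxyl-flanking C3' and C5' and the ring B positions B3 and B6, and deliver 6.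

Step 1. The double coupling may stall after the first C–O bond, because the second oxidative addition into the more electron-rich, ortho-substituted aryl iodide is slower, and hydrodeiodination may compete. The fallback sets out from 1 and returns at 3, and inverts the polarity of the ring B partner. Double iodine–lithium exchange on 1 (n-BuLi, THF, −78 °C), trapping with B(OiPr)3 and aqueous HCl should give (2,5-dimethoxy-1,4-phenylene)diboronic acid F4. A Chan–Lam–Evans coupling of F4 with 2 (Cu(OAc)2, divalent copper, catalytic; pyridine, 4 Å molecular sieves, CH2Cl2, air, rt) should then form both C–O bonds at room temperature and give 3.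

Step 4. Cleavage of the two methyl ethers flanked by bromine and aryloxy groups may remain incomplete, or the freed ring B hydroquinone may be air-oxidised during the acidic work-up. The fallback sets out from 6 and returns at 7, and removes the methyl groups oxidatively. The outer phenols would be acetylated (Ac2O, pyridine, rt) to give 1,4-bis(4-acetoxy-2,3,5-tribromophenoxy)-2,5-dibromo-3,6-dimethoxybenzene F5. (NH4)2Ce(NO3)6 (tetravalent cerium; MeCN/H2O, 0 °C) should oxidise the para-dimethoxy ring B, with loss of both methyl groups as methanol, to 2,5-bis(4-acetoxy-2,3,5-tribromophenoxy)-3,6-dibromo-1,4-benzoquinone F6. Na2S2O4 (EtOAc/H2O, rt) would reduce the quinone to 2,5-bis(4-acetoxy-2,3,5-tribromophenoxy)-3,6-dibromobenzene-1,4-diol F7. Degassed HCl in MeOH (40 °C) would then cleave the acetates and give 7.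

Further compounds
F1 | step 3 | 4-(benzyloxy)-2-bromophenol | Oc1ccc(OCc2ccccc2)cc1Br
F2 | step 3 | 1,4-bis[4-(benzyloxy)-2-bromophenoxy]-2,5-dimethoxybenzene | COc1cc(Oc2ccc(OCc3ccccc3)cc2Br)c(OC)cc1Oc1ccc(OCc2ccccc2)cc1Br
F3 | step 3 | 4,4'-[(2,5-dimethoxy-1,4-phenylene)bis(oxy)]bis(3-bromophenol) | COc1cc(Oc2ccc(O)cc2Br)c(OC)cc1Oc1ccc(O)cc1Br
F4 | step 1 | (2,5-dimethoxy-1,4-phenylene)diboronic acid | COc1cc(B(O)O)c(OC)cc1B(O)O
F5 | step 4 | 1,4-bis(4-acetoxy-2,3,5-tribromophenoxy)-2,5-dibromo-3,6-dimethoxybenzene | COc1c(Br)c(Oc2cc(Br)c(OC(C)=O)c(Br)c2Br)c(OC)c(Br)c1Oc1cc(Br)c(OC(C)=O)c(Br)c1Br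
F6 | step 4 | 2,5-bis(4-acetoxy-2,3,5-tribromophenoxy)-3,6-dibromo-1,4-benzoquinone | O=C1C(Br)=C(Oc2cc(Br)c(OC(C)=O)c(Br)c2Br)C(=O)C(Br)=C1Oc1cc(Br)c(OC(C)=O)c(Br)c1Br
F7 | step 4 | 2,5-bis(4-acetoxy-2,3,5-tribromophenoxy)-3,6-dibromobenzene-1,4-diol | Oc1c(Br)c(Oc2cc(Br)c(OC(C)=O)c(Br)c2Br)c(O)c(Br)c1Oc1cc(Br)c(OC(C)=O)c(Br)c1Br
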